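**Strategy.** The route rests on disconnecting C5–C6, so that ring B is closed last on a precursor in which the 19,10-lactone-bridged ring A and the C/D bicyclooctane are already joined through C9–C10. The key step is a Rh(II)-carbenoid 1,5 C–H insertion: the C6 diazo ester on quaternary C8 (no β-hydrogen) inserts into the C5 methylene, the one-carbon bridge between the fully substituted C4 and C10 of ring A, with H-5β shielded by a 1β,3β-carbonate. One operation forms ring B and sets C5 and C6. The precursor is assembled from a verbenone-derived C/D chloride and a Fráter–Seebach dianion, then metathesis and epoxide lactonisation.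

Key step: step 16

Remark: gibberellin (GA) atom numbering and the usual GA face descriptors (3β-OH, H-5β, H-9β, 6β-carboxyl, lactone oxygen on C10α) are used for later intermediates; enantiopure (1R,5R)-verbenone and the (R)-chlorohydrin ester are the sources of absolute configuration, and the SMILES strings are authoritative.

**Step 1**
Reactants: 1 (1R,5R)-(+)-verbenone
Product: 2 (1R,5S)-4-(bromomethyl)-6,6-dimethylbicyclo[3.1.1]hept-3-en-2-one
Conditions: NBS (1.05 equiv), AIBN (cat.), PhCF3, 80 °C
Reagents that add atoms: N-bromosuccinimide, O=C1CCC(=O)N1Br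
Why: Wohl–Ziegler radical bromination should take place at the C4 methyl group, the only γ-position that can give a delocalised radical (the other γ-carbon is a bridgehead), and it touches neither stereocentre.

**Step 2**
Reactants: 2 (1R,5S)-4-(bromomethyl)-6,6-dimethylbicyclo[3.1.1]hept-3-en-2-one
Product: 3 methyl 2-[(1S,5R)-6,6-dimethyl-4-oxobicyclo[3.1.1]hept-2-en-2-yl]acetate
Conditions: PdCl2(PPh3)2 (2 mol%), CO (5 bar), MeOH, Et3N, THF, 50 °C
Reagents that add atoms: carbon monoxide, [C-]#[O+]; methanol, CO
Why: Pd-catalysed alkoxycarbonylation of an allylic bromide (oxidative addition, CO insertion, methanolysis) should give the two-carbon C6–C7 arm as a methyl ester while the C=C stays conjugated with the ketone.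

**Step 3**
Reactants: 3 methyl 2-[(1S,5R)-6,6-dimethyl-4-oxobicyclo[3.1.1]hept-2-en-2-yl]acetate; 4 allenyltributylstannane
Product: 5 methyl 2-[(1R,2R,5R)-6,6-dimethyl-4-oxo-2-(prop-2-yn-1-yl)bicyclo[3.1.1]heptan-2-yl]acetate
Conditions: TiCl4 (1.1 equiv), CH2Cl2, −78 °C; aq. NaHCO3 quench at −78 °C
Reagents that add atoms: none
Why: TiCl4-promoted conjugate propargylation of an enone by an allenylstannane (SE2′, Sakurai type) should deliver the propargyl group to the β-carbon from the face anti to the CMe2 bridge, as in conjugate additions to verbenone, which sets the quaternary centre (future C8) with the acetate arm syn to the bridge.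

**Step 4**
Reactants: 5 methyl 2-[(1R,2R,5R)-6,6-dimethyl-4-oxo-2-(prop-2-yn-1-yl)bicyclo[3.1.1]heptan-2-yl]acetate
Product: 8 methyl 2-[(1R,2S)-5-oxo-2-(prop-1-en-2-yl)-1-(prop-2-yn-1-yl)cyclohexyl]acetate, via lactonium silyl enol ether 6 (not isolated), via isopropenyl silyl enol ether 7 (not isolated)
Conditions: TMSOTf (1.2 equiv), CH2Cl2, −78 → −20 °C; then 2,6-di-tert-butyl-4-methylpyridine (2 equiv), −20 → 0 °C; aq. citric acid work-up
Reagents that add atoms: trimethylsilyl trifluoromethanesulfonate, C[Si](C)(C)OS(=O)(=O)C(F)(F)F (its atoms stay only in 6 and 7)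
Why: Lewis-acid-promoted cyclobutane fragmentation of a pinanone (the nopinone ring opening) should break the bond between the carbonyl α-bridgehead and the CMe2 carbon on O-silylation, the tertiary cation being held by the cis ester carbonyl as a six-membered lactonium ion from which the hindered base removes a methyl proton (Hofmann sense) to give the isopropenyl group (future C10, C1, C5), with both ring stereocentres untouched.

**Step 5**
Reactants: 8 methyl 2-[(1R,2S)-5-oxo-2-(prop-1-en-2-yl)-1-(prop-2-yn-1-yl)cyclohexyl]acetate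
Product: 9 methyl 2-[(1R,2S,5S)-5-hydroxy-6-methylidene-2-(prop-1-en-2-yl)bicyclo[3.2.1]octan-1-yl]acetate
Conditions: SmI2 (2.5 equiv), HMPA, t-BuOH, THF, 0 °C
Reagents that add atoms: none
Why: SmI2 ketyl–alkyne reductive cyclisation (5-exo-dig) should close ring D, and because the propargyl arm can reach the ketyl carbon only across its own face, the bridgehead carbinol C13 and the exocyclic methylene form with the only possible relative configuration (the 6-endo path to the isopropenyl group needs a boat and should be slower).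

**Step 6**
Reactants: 9 methyl 2-[(1R,2S,5S)-5-hydroxy-6-methylidene-2-(prop-1-en-2-yl)bicyclo[3.2.1]octan-1-yl]acetate
Product: 10 methyl 2-[(1R,2S,5S)-6-methylidene-2-(prop-1-en-2-yl)-5-(triethylsilyloxy)bicyclo[3.2.1]octan-1-yl]acetate
Conditions: TESOTf, 2,6-lutidine, CH2Cl2, −78 → 0 °C
Reagents that add atoms: triethylsilyl trifluoromethanesulfonate, CC[Si](CC)(CC)OS(=O)(=O)C(F)(F)F
Why: Silyl triflate silylation of the hindered tertiary alcohol should mask 13-OH for the basic, oxidative and carbenoid steps and remove the allylic hydroxyl that would otherwise direct reagents to C16=C17.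

**Step 7**
Reactants: 10 methyl 2-[(1R,2S,5S)-6-methylidene-2-(prop-1-en-2-yl)-5-(triethylsilyloxy)bicyclo[3.2.1]octan-1-yl]acetate
Product: 11 methyl 2-[(1R,2R,5S)-2-(3-chloroprop-1-en-2-yl)-6-methylidene-5-(triethylsilyloxy)bicyclo[3.2.1]octan-1-yl]acetate
Conditions: Ca(OCl)2, CO2 (solid), CH2Cl2/H2O, 0 °C
Reagents that add atoms: calcium hypochlorite, [Ca+2].[O-]Cl.[O-]Cl
Why: Ene-type allylic chlorination by HOCl (attack at the terminal CH2, loss of a methyl proton) should convert the isopropenyl group into the 2-substituted allyl chloride, while the ring-D methylene is spared because it is deactivated and shielded by the silyloxy-bearing C13 and its only allylic hydrogens would give a strained endocyclic alkene.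

**Step 8**
Reactants: 12 ethyl (3R)-4-chloro-3-hydroxybutanoate
Product: 13 ethyl 2-[(2R)-oxiran-2-yl]acetate
Conditions: Ag2O (1 equiv), MeCN, 60 °C
Reagents that add atoms: none
Why: Silver-assisted intramolecular Williamson closure of the chlorohydrin under neutral conditions should avoid β-elimination to the hydroxycrotonate and leaves the carbinol stereocentre untouched.

**Step 9**
Reactants: 13 ethyl 2-[(2R)-oxiran-2-yl]acetate; 14 vinylmagnesium bromide
Product: 15 ethyl (3S)-3-hydroxyhex-5-enoate
Conditions: CuI (10 mol%), THF, −40 °C; aq. NH4Cl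
Reagents that add atoms: none
Why: Copper-catalysed SN2 opening of the terminal epoxide at its CH2 end should be faster than attack on the ester at low temperature, and the stereocentre (future C3) is retained (the descriptor changes only by priority).

**Step 10**
Reactants: 15 ethyl (3S)-3-hydroxyhex-5-enoate
Product: 16 ethyl (2S,3S)-3-hydroxy-2-methylhex-5-enoate
Conditions: LDA (2.2 equiv), THF, −50 °C; MeI, DMPU, −50 → −20 °C
Reagents that add atoms: iodomethane, CI
Why: Fráter–Seebach alkylation of the chelated β-hydroxy ester dianion should give the anti methyl ester, and this centre becomes the enolate carbon again in step 11, so only its substitution matters.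

**Step 11**
Reactants: 16 ethyl (2S,3S)-3-hydroxy-2-methylhex-5-enoate; 11 methyl 2-[(1R,2R,5S)-2-(3-chloroprop-1-en-2-yl)-6-methylidene-5-(triethylsilyloxy)bicyclo[3.2.1]octan-1-yl]acetate
Product: 17 ethyl (2S,3S)-3-hydroxy-2-methyl-2-[2-(C/D unit)prop-2-en-1-yl]hex-5-enoate (C/D unit = the bicyclooctan-2-yl group of 11, bonded through GA C9)
Conditions: 16 (1.5 equiv), LDA (3.2 equiv), THF, −50 → −20 °C; then 11, NaI (cat.), DMPU, −20 → 0 °C
Reagents that add atoms: none
Why: A second Fráter–Seebach alkylation should create quaternary C4 under control of the C3 alkoxide, the allyl electrophile entering anti to the carbinol side chain of the chelated dianion so that C5 is anti and the methyl syn to the C3–O bond (the GA configuration), and SN2 and SN2′ attack give the same product because the two allyl termini are equivalent.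

**Step 12**
Reactants: 17 ethyl (2S,3S)-3-hydroxy-2-methyl-2-[2-(C/D unit)prop-2-en-1-yl]hex-5-enoate
Product: 18 ethyl (1S,6S)-6-hydroxy-1-methyl-3-(C/D unit)cyclohex-3-ene-1-carboxylate (ring A with the C1=C10 double bond)
Conditions: Grubbs second-generation catalyst (5 mol%), CH2Cl2, 40 °C
Reagents that add atoms: none
Why: Ring-closing metathesis of the monosubstituted alkene with the 1,1-disubstituted alkene should form the trisubstituted cyclohexene of ring A, the hindered ring-D methylene being unable to engage, and no stereocentre is formed.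

**Step 13**
Reactants: 18 ethyl (1S,6S)-6-hydroxy-1-methyl-3-(C/D unit)cyclohex-3-ene-1-carboxylate
Product: 20 ring-A lactone diol (1β,3β-dihydroxy-19,10α-lactone, C5 still CH2, 7-methyl ester, 13-O-TES), via epoxy alcohol 19 (not isolated)
Conditions: VO(acac)2 (5 mol%), t-BuOOH, CH2Cl2, 0 °C → rt; then CSA (0.2 equiv), wet CH2Cl2, rt
Reagents that add atoms: tert-butyl hydroperoxide, CC(C)(C)OO; water, O
Why: Hydroxyl-directed vanadium epoxidation of the homoallylic alcohol should place the oxirane on the β-face (syn to 3β-OH, anti to the C19 ester), and acid then triggers 5-exo anti opening at tertiary C10 by the ester carbonyl with hydrolysis of the lactonium ion, which sets the C10α lactone oxygen and the 1β-hydroxyl by trans-diaxial opening.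

**Step 14**
Reactants: 20 ring-A lactone diol
Product: 21 1β,3β-O-carbonate of 20
Conditions: 1,1′-carbonyldiimidazole (1.5 equiv), DMAP (cat.), toluene, 80 °C
Reagents that add atoms: 1,1′-carbonyldiimidazole, O=C(n1ccnc1)n1ccnc1
Why: The syn-diaxial 1β,3β-diol should close readily to a six-membered cyclic carbonate, which has no acidic hydrogens, deactivates the C1–H bond and covers H-5β.

**Step 15**
Reactants: 21 1β,3β-O-carbonate of 20
Product: 23 C6 diazo ester of 21, via trifluoroacetyl ester 22 (not isolated)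
Conditions: LDA (1.2 equiv), THF, −78 °C; CF3CO2CH2CF3; then MsN3, Et3N, H2O (1 equiv), MeCN, rt
Reagents that add atoms: methanesulfonyl azide, CS(=O)(=O)N=[N+]=[N-]; 2,2,2-trifluoroethyl trifluoroacetate, O=C(OCC(F)(F)F)C(F)(F)F (its atoms stay only in 22)
Why: Deacylative (detrifluoroacetylative Regitz) diazo transfer should work because C6 carries the only enolisable hydrogens in 21 (C4 is quaternary, the carbonate and silyl ether are inert to LDA at −78 °C).

**Step 16**
Reactants: 23 C6 diazo ester of 21
Product: 24 GA55 7-methyl ester 1β,3β-O-carbonate 13-O-triethylsilyl ether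
Conditions: Rh2(esp)2 (1 mol%), CH2Cl2, 40 °C, slow addition of 23, 4 Å MS
Reagents that add atoms: none
Why: Loss of N2 from 23 gives an electrophilic Rh(II) carbenoid at C6 that inserts in a concerted three-centre fashion into a C5–H bond, the standard intramolecular 1,5 C–H insertion of α-diazo esters (Taber-type cyclopentane synthesis). Ring B (C5–C6–C8–C9–C10) closes by forming C5–C6 through a five-membered-ring transition state, and it is the only ring formed. C5 is set by site selection with retention: H-5β is syn-axial to the two carbonate oxygens on C1 and C3 and is blocked, so the carbenoid should take H-5α, which puts C6 on the α-face trans to H-5β (the natural trans A/B fusion). C6 is set in the same transition state with the CO2Me group anti to C4 (6β-ester), which should also be the more stable epimer, so mild base in step 17 can correct a minor isomer. The step needs C5–H insertion to beat β-hydride shift, O–H insertion and insertion at C1–H: C8 is quaternary, every hydroxyl is masked, the C1–H bond is deactivated by its acyloxy oxygen, and all other C–H bonds are 1,3, 1,4 or 1,6 to C6.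

**Step 17**
Reactants: 24 GA55 7-methyl ester 1β,3β-O-carbonate 13-O-triethylsilyl ether
Product: 25 GA55 7-methyl ester 13-O-triethylsilyl ether
Conditions: K2CO3 (0.5 equiv), MeOH, 0 °C → rt
Reagents that add atoms: none
Why: Methanolysis (transesterification) of the strained cyclic carbonate should free the 1β,3β-diol while the hindered methyl ester and the γ-lactone remain, under conditions too mild for retro-aldol epimerisation at C3.

**Step 18**
Reactants: 25 GA55 7-methyl ester 13-O-triethylsilyl ether
Product: 26 GA55 13-O-triethylsilyl ether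
Conditions: n-PrSLi, HMPA, rt; then 1 M HCl work-up at 0 °C
Reagents that add atoms: none
Why: SN2 demethylation by thiolate (Bartlett–Johnson), the classical way to free hindered gibberellin 7-carboxyls, attacks only the O-methyl carbon, so the lactone and the base-sensitive 3β-hydroxyl should survive.

**Step 19**
Reactants: 26 GA55 13-O-triethylsilyl ether
Product: 27 GA55
Conditions: HF·pyridine, THF, 0 °C → rt
Reagents that add atoms: none
Why: Fluoride-mediated cleavage of the tertiary silyl ether is mild enough to avoid the acid-induced rearrangement of the 13-hydroxy-16-ene C/D system.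

**Compound list**

1 | (1R,5R)-(+)-verbenone, (1R,5R)-4,6,6-trimethylbicyclo[3.1.1]hept-3-en-2-one | O=C1C=C(C)[C@H]2C[C@@H]1C2(C)C | starting material
2 | (1R,5S)-4-(bromomethyl)-6,6-dimethylbicyclo[3.1.1]hept-3-en-2-one | O=C1C=C(CBr)[C@H]2C[C@@H]1C2(C)C | intermediate
3 | methyl 2-[(1S,5R)-6,6-dimethyl-4-oxobicyclo[3.1.1]hept-2-en-2-yl]acetate | O=C1C=C(CC(=O)OC)[C@H]2C[C@@H]1C2(C)C | intermediate
4 | allenyltributylstannane, tributyl(propa-1,2-dien-1-yl)stannane | CCCC[Sn](CCCC)(CCCC)C=C=C | starting material
5 | methyl 2-[(1R,2R,5R)-6,6-dimethyl-4-oxo-2-(prop-2-yn-1-yl)bicyclo[3.1.1]heptan-2-yl]acetate (propargyl anti, acetate arm syn to the CMe2 bridge) | O=C1C[C@](CC#C)(CC(=O)OC)[C@H]2C[C@@H]1C2(C)C | intermediate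
6 | lactonium silyl enol ether: ring-opened cation held by the ester carbonyl as an O-methyl δ-lactonium triflate, ketone as its TMS enol ether (ring configuration as in 8) | C[Si](C)(C)OC1C[C@]2(CC#C)CC(OC)=[O+]C(C)(C)[C@@H]2CC=1.[O-]S(=O)(=O)C(F)(F)F | intermediate
7 | isopropenyl silyl enol ether: TMS enol ether of 8 | C[Si](C)(C)OC1C[C@](CC#C)(CC(=O)OC)[C@H](C(C)=C)CC=1 | intermediate
8 | methyl 2-[(1R,2S)-5-oxo-2-(prop-1-en-2-yl)-1-(prop-2-yn-1-yl)cyclohexyl]acetate | O=C1C[C@](CC#C)(CC(=O)OC)[C@H](C(C)=C)CC1 | intermediate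
9 | methyl 2-[(1R,2S,5S)-5-hydroxy-6-methylidene-2-(prop-1-en-2-yl)bicyclo[3.2.1]octan-1-yl]acetate | C=C1C[C@]2(CC(=O)OC)C[C@@]1(O)CC[C@H]2C(C)=C | intermediate
10 | methyl 2-[(1R,2S,5S)-6-methylidene-2-(prop-1-en-2-yl)-5-(triethylsilyloxy)bicyclo[3.2.1]octan-1-yl]acetate | C=C1C[C@]2(CC(=O)OC)C[C@@]1(O[Si](CC)(CC)CC)CC[C@H]2C(C)=C | intermediate
11 | methyl 2-[(1R,2R,5S)-2-(3-chloroprop-1-en-2-yl)-6-methylidene-5-(triethylsilyloxy)bicyclo[3.2.1]octan-1-yl]acetate | C=C1C[C@]2(CC(=O)OC)C[C@@]1(O[Si](CC)(CC)CC)CC[C@H]2C(=C)CCl | intermediate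
12 | ethyl (3R)-4-chloro-3-hydroxybutanoate | CCOC(=O)C[C@@H](O)CCl | starting material
13 | ethyl 2-[(2R)-oxiran-2-yl]acetate | CCOC(=O)C[C@@H]1CO1 | intermediate
14 | vinylmagnesium bromide | C=C[Mg]Br | starting material
15 | ethyl (3S)-3-hydroxyhex-5-enoate | CCOC(=O)C[C@@H](O)CC=C | intermediate
16 | ethyl (2S,3S)-3-hydroxy-2-methylhex-5-enoate | CCOC(=O)[C@@H](C)[C@@H](O)CC=C | intermediate
17 | ethyl (2S,3S)-3-hydroxy-2-methyl-2-[2-(C/D unit)prop-2-en-1-yl]hex-5-enoate; C/D unit = 1-(2-methoxy-2-oxoethyl)-6-methylidene-5-(triethylsilyloxy)bicyclo[3.2.1]octan-2-yl of 11, configuration unchanged | C=C1C[C@]2(CC(=O)OC)C[C@@]1(O[Si](CC)(CC)CC)CC[C@H]2C(=C)C[C@](C)(C(=O)OCC)[C@@H](O)CC=C | intermediate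
18 | ethyl (1S,6S)-6-hydroxy-1-methyl-3-(C/D unit)cyclohex-3-ene-1-carboxylate (ring A, GA C1=C10, 3β-OH cis to the C4 methyl) | C=C1C[C@]2(CC(=O)OC)C[C@@]1(O[Si](CC)(CC)CC)CC[C@H]2C1=CC[C@H](O)[C@@](C)(C(=O)OCC)C1 | intermediate
19 | epoxy alcohol: 1β,10β-epoxide of 18 (oxirane on the face of the 3-OH) | C=C1C[C@]2(CC(=O)OC)C[C@@]1(O[Si](CC)(CC)CC)CC[C@H]2[C@@]12O[C@@H]1C[C@H](O)[C@@](C)(C(=O)OCC)C2 | intermediate
20 | ring-A lactone diol: 1β,3β-dihydroxy-19,10α-lactone with C5 as CH2, C6 as the CH2 of the methyl acetate arm on C8, 13-O-TES (GA55 skeleton lacking the C5–C6 bond) | C=C1C[C@]2(CC(=O)OC)C[C@@]1(O[Si](CC)(CC)CC)CC[C@H]2[C@@]12OC(=O)[C@@](C)(C1)[C@@H](O)C[C@H]2O | intermediate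
21 | 1β,3β-O-carbonate (cyclic carbonate) of 20 | C=C1C[C@]2(CC(=O)OC)C[C@@]1(O[Si](CC)(CC)CC)CC[C@H]2[C@@]12OC(=O)[C@@](C)(C1)[C@@H](O3)C[C@H]2OC3=O | intermediate
22 | trifluoroacetyl ester: C6-trifluoroacetyl derivative of 21 (C6 configuration undefined) | C=C1C[C@]2(C(C(=O)C(F)(F)F)C(=O)OC)C[C@@]1(O[Si](CC)(CC)CC)CC[C@H]2[C@@]12OC(=O)[C@@](C)(C1)[C@@H](O3)C[C@H]2OC3=O | intermediate
23 | C6 diazo ester of 21 (methyl 2-diazoacetate arm on C8) | C=C1C[C@]2(C(=[N+]=[N-])C(=O)OC)C[C@@]1(O[Si](CC)(CC)CC)CC[C@H]2[C@@]12OC(=O)[C@@](C)(C1)[C@@H](O3)C[C@H]2OC3=O | intermediate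
24 | GA55 7-methyl ester 1β,3β-O-carbonate 13-O-triethylsilyl ether | C=C1C[C@]23C[C@@]1(O[Si](CC)(CC)CC)CC[C@H]2[C@@]12OC(=O)[C@@](C)([C@H]1[C@@H]3C(=O)OC)[C@@H](O4)C[C@H]2OC4=O | intermediate
25 | GA55 7-methyl ester 13-O-triethylsilyl ether | C=C1C[C@]23C[C@@]1(O[Si](CC)(CC)CC)CC[C@H]2[C@@]12OC(=O)[C@@](C)([C@H]1[C@@H]3C(=O)OC)[C@@H](O)C[C@H]2O | intermediate
26 | GA55 13-O-triethylsilyl ether | C=C1C[C@]23C[C@@]1(O[Si](CC)(CC)CC)CC[C@H]2[C@@]12OC(=O)[C@@](C)([C@H]1[C@@H]3C(=O)O)[C@@H](O)C[C@H]2O | intermediate
27 | GA55 (1β,3β,13-trihydroxy C19-gibberellin 19,10-lactone 7-oic acid) | C=C1C[C@]23C[C@@]1(O)CC[C@H]2[C@@]12OC(=O)[C@@](C)([C@H]1[C@@H]3C(=O)O)[C@@H](O)C[C@H]2O | target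

**Step count:** 19 steps in total; longest linear sequence 16 steps (steps 1–7 and 11–19).

**Steps most likely to fail**

1. Step 16 (key step). The carbenoid may be diverted instead of inserting at H-5α: insertion at C1–H or at H-5β, attack on a carbonyl oxygen, or dimerisation, because the C5–H bonds are inductively deactivated by the lactone. Fallback: close ring B on the more reactive allylic C5–H of the cyclohexene, before the lactone is made. It sets out from 18. Silylation (TESCl, imidazole) would give the 3-O-triethylsilyl ether of 18 F1. The acylation/diazo transfer of step 15 would give the diazo ester F2. Rh2(esp)2 would then insert into the allylic C5–H to give the ring-B-closed 1(10)-ene F3. Selective cleavage of the secondary silyl ether (PPTS, MeOH) would give the homoallylic alcohol F4. Directed epoxidation (VO(acac)2, t-BuOOH) would give the 1β,10β-epoxide F5, and CSA-promoted lactonisation of F5 comes back to the route at 25.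

2. Step 4. The ester-bridged cation may be dealkylated to a δ-lactone, or may lose the ring proton instead of a methyl proton (isopropylidene isomer). Fallback: make the lactone on purpose and open it afterwards. It sets out from 5. Saponification (LiOH, THF/H2O) would give the carboxylic acid F6. TsOH in CH2Cl2 would cleave the cyclobutane with capture of the cation by the carboxyl group, giving the keto δ-lactone F7. TMSCl/NaI (alkyl–oxygen cleavage of the tertiary lactone to the tertiary iodide silyl ester) followed by DBU would give the isopropenyl keto acid F8, and TMSCHN2 esterification of F8 comes back to the route at 8.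

3. Step 7. Chemoselectivity between the two 1,1-disubstituted alkenes may be poor (chlorination or chlorohydrin formation at C16=C17). Fallback: chlorinate before ring D exists. It sets out from 8. The same HOCl conditions would give the allylic chloride ketone F9 (the alkyne and ketone are inert). AgBF4 in aqueous acetone would give the allylic alcohol F10. The SmI2 cyclisation of step 5 would give the bicyclic diol F11. MsCl, LiCl and collidine in DMF would convert only the primary allylic hydroxyl into the chloride F12, and TESOTf/2,6-lutidine silylation of F12 comes back to the route at 11.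

**Further compounds**

F1 | step 16 | 3-O-triethylsilyl ether of 18 | C=C1C[C@]2(CC(=O)OC)C[C@@]1(O[Si](CC)(CC)CC)CC[C@H]2C1=CC[C@H](O[Si](CC)(CC)CC)[C@@](C)(C(=O)OCC)C1
F2 | step 16 | C6 diazo ester of F1 | C=C1C[C@]2(C(=[N+]=[N-])C(=O)OC)C[C@@]1(O[Si](CC)(CC)CC)CC[C@H]2C1=CC[C@H](O[Si](CC)(CC)CC)[C@@](C)(C(=O)OCC)C1
F3 | step 16 | ring-B-closed 1(10)-ene: 19-ethyl 7-methyl diester, 3,13-bis-O-TES | C=C1C[C@]23C[C@@]1(O[Si](CC)(CC)CC)CC[C@H]2C1=CC[C@H](O[Si](CC)(CC)CC)[C@@](C)(C(=O)OCC)[C@H]1[C@@H]3C(=O)OC
F4 | step 16 | 3β-hydroxy 1(10)-ene: 19-ethyl 7-methyl diester, 13-O-TES | C=C1C[C@]23C[C@@]1(O[Si](CC)(CC)CC)CC[C@H]2C1=CC[C@H](O)[C@@](C)(C(=O)OCC)[C@H]1[C@@H]3C(=O)OC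
F5 | step 16 | 1β,10β-epoxide of F4 | C=C1C[C@]23C[C@@]1(O[Si](CC)(CC)CC)CC[C@H]2[C@@]12O[C@@H]1C[C@H](O)[C@@](C)(C(=O)OCC)[C@H]2[C@@H]3C(=O)OC
F6 | step 4 | carboxylic acid of 5 | O=C1C[C@](CC#C)(CC(=O)O)[C@H]2C[C@@H]1C2(C)C
F7 | step 4 | keto δ-lactone (arm carboxyl bonded to the former CMe2 carbon) | O=C1C[C@]2(CC#C)CC(=O)OC(C)(C)[C@@H]2CC1
F8 | step 4 | isopropenyl keto acid (carboxylic acid of 8) | O=C1C[C@](CC#C)(CC(=O)O)[C@H](C(C)=C)CC1
F9 | step 7 | allylic chloride of 8 | O=C1C[C@](CC#C)(CC(=O)OC)[C@H](C(=C)CCl)CC1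
F10 | step 7 | allylic alcohol of 8 | O=C1C[C@](CC#C)(CC(=O)OC)[C@H](C(=C)CO)CC1
F11 | step 7 | bicyclic diol (13-OH and primary allylic OH) | C=C1C[C@]2(CC(=O)OC)C[C@@]1(O)CC[C@H]2C(=C)CO
F12 | step 7 | allylic chloride with free 13-OH (desilyl 11) | C=C1C[C@]2(CC(=O)OC)C[C@@]1(O)CC[C@H]2C(=C)CCl
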